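J and Z come from equal charges of G and X, so once both are consumed the share of J stands at half; I take that symmetric end as the zero of my scale and ask what a flask shows above it.

| flask | G | X | L | D | temperature | remark | time |
|---|---|---|---|---|---|---|---|
| green | 1 M | 1 M | 200 mM (held) | 4 mM | 65 °C | run made earlier |  |
| ochre | 1 M | 1 M | 200 mM (held) | 4 mM | 82 °C | run made earlier |  |
| epsilon | 2.0 M | 2.0 M | 200 mM (held) | 4.0 mM |  | at 95 °C until 8.0 h, from then on at 70 °C | 15 h |
| alpha | 2.0 M | 2.0 M | 200 mM (held) | 4.0 mM | 95 °C |  | 15 h |
| delta | 2.0 M | 2.0 M | 200 mM (held) | 4.0 mM | 70 °C |  | 15 h |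

- green (time / h: J / %, Z / %, G / %): 3.00: 21.1, 9.0, 27.2; 4.00: 25.5, 13.2, 24.0; 6.00: 34.2, 16.0, 17.2; 12.0: 45.0, 30.0, 5.9; 20.0: 48.8, 40.1, 3.3; 25.0: 48.7, 42.0, 0; 40.0: 50.4, 47.1, 0.9
- ochre (time / h: J / %, Z / %, G / %): 1.33: 15.2, 7.0, 33.3; 2.00: 24.5, 9.4, 25.7; 3.00: 31.6, 14.6, 20.9; 5.00: 40.4, 22.2, 8.9; 8.00: 45.3, 32.3, 2.9; 12.0: 50.6, 37.3, 0.5; 20.0: 51.1, 45.6, 0

(scatter of a reading: 1 percentage point)

- D is single-handed; G and X are mirror images of each other, charged as a racemate, each of them at the stated concentration
- at the start none of E is dissolved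
- the numbers in the tables scatter with a standard deviation of 1 percentage point
- steps under discussion: E + D + G -> D + J; E + D + X -> D + Z; L <-> E; 2 E -> Q

- the flask that comes out highest in share of J in all that became J or Z, or "all alike" when all lie within 1.5 percentage points (epsilon / alpha / delta / all alike)
- share of J in all that became J or Z, epsilon
- share of J in all that became J or Z, alpha
- share of J in all that became J or Z, delta

X is not tabulated, but each Z cost one X, so I read X from Z. The steps under discussion run G and X on the same E and D, so in a flask at one temperature, if each is first order in its substrate, E and time cancel in the ratio of ln(fraction of G left) to ln(fraction of X left). The green run at 6.00 h reads 2.77 and the ochre run at 3.00 h reads 2.53, so I carry their mean as the selectivity factor s = 2.65. With a fraction x of X left, G stands at x^s, and the share of J is what G lost over what G and X lost together.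

Green's X, at 40.0% of its charge by 12.0 h, carried on at that pace for the 15 h of delta, gives me x = 31.8% and a share of 58.3% for delta, though delta is hotter and holds twice the charge of green, so this x is a rough estimate.

The forecast names delta, with 57.5% there, 54% for epsilon and 52.2% for alpha: “The share of J therefore depends only on conversion, and the least-converted flask scores highest.” My delta stands 0.80 percentage points above its figure.

Delta comes out highest, at 57.6%, against 53.9% for epsilon and 52.0% for alpha.

    E + D + G → D + J (k = 0.130 L² mol⁻² s⁻¹, Ea = 52.0 kJ mol⁻¹)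
    E + D + X → D + Z (k = 0.0480 L² mol⁻² s⁻¹, Ea = 53.0 kJ mol⁻¹)
    L ⇌ E, rate k3*(csat - [E]) (kL = 0.00260 s⁻¹)
    2 E → Q (k = 0.00500 L mol⁻¹ s⁻¹, Ea = 72.0 kJ mol⁻¹)
    (constants at 70 °C)

Dissolved E in epsilon goes from 0.0723 M at 7.50 h to 0.131 M at 15.0 h, yet s with the 15% of X left in epsilon gives 53.9%, beside the 53.9% computed.

In the flask like alpha but kept at 70 °C, 29% of X is left, so s gives 57.5%; the computed share is 57.6%.

(All runs come from a simulation for substances that don't exist; the scatter is artificial.)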